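**Strategy.** The route rests on cutting the bond from C8 to the prenyl CH2 back to an O5–CH2 ether. On ring A, O5 and C8 are para, and both carbons ortho to O5 are blocked (C4a by the C4 carbonyl, C6 by OMe). A Claisen–Cope relay ([3,3] then [3,3]) can therefore deliver the prenyl group, unrearranged, only to C8 and free the 5-OH in the same operation. Its precursor is (2S)-6-methoxy-7-(methoxymethoxy)-5-(prenyloxy)flavanone. There the prenyl ether first serves as the O5 protecting group while ring B and C2 are added to an achiral chromone by enantioselective rhodium-catalysed 1,4-addition of phenylboronic acid.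

Key step: step 8

Assumption: the chiral diene of step 7 is taken to show the same sense of induction with the chromone as with simple cyclic enones; if it proves opposite, the enantiomeric ligand is used.

**Step 1**
Reactants: 1 3,4,5-trimethoxyphenol
Product: 2 1-(2-hydroxy-4,5,6-trimethoxyphenyl)ethan-1-one
Conditions: AcOH, BF3·OEt2, 90 °C; then H2O
Reagents that add atoms: acetic acid, CC(=O)O
Why: Friedel–Crafts (Nencki-type) C-acylation of the electron-rich phenol; the two positions ortho to OH are equivalent and the para position is blocked, so only one chelated ortho-hydroxy ketone can form.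

**Step 2**
Reactants: 2 1-(2-hydroxy-4,5,6-trimethoxyphenyl)ethan-1-one
Product: 4 5,6,7-trimethoxy-4H-chromen-4-one, via dimethylamino enone 3 (not isolated)
Conditions: Me2NCH(OMe)2 (2 equiv), toluene, 105 °C; evaporate; then AcOH, 90 °C
Reagents that add atoms: N,N-dimethylformamide dimethyl acetal, COC(OC)N(C)C
Why: Enaminone formation from the methyl ketone and the amide acetal, then acid-promoted addition–elimination (chromone synthesis from an ortho-hydroxyaryl enaminone); the only free OH of 2 becomes O1, which fixes the ring oxygen before the methyl ethers are touched.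

**Step 3**
Reactants: 4 5,6,7-trimethoxy-4H-chromen-4-one
Product: 5 5,6,7-trihydroxy-4H-chromen-4-one
Conditions: BBr3 (6 equiv), CH2Cl2, −78 °C to rt; then H2O
Reagents that add atoms: none
Why: Lewis-acid cleavage of aryl methyl ethers (BBr3 demethylation) should be exhaustive here, and the chromone ring carries no group that BBr3 attacks.

**Step 4**
Reactants: 5 5,6,7-trihydroxy-4H-chromen-4-one
Product: 6 5,6-dihydroxy-7-(methoxymethoxy)-4H-chromen-4-one
Conditions: MOMCl (1.05 equiv), K2CO3 (1.1 equiv), acetone, 0 °C, Ar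
Reagents that add atoms: chloromethyl methyl ether, COCCl
Why: Williamson-type O-alkylation under limiting base; the 7-OH is para to C4a and so a vinylogous acid conjugated with the C4 carbonyl, and should be ionised and alkylated first, whereas 6-OH is not conjugated and 5-OH is held in a hydrogen bond to O4.

**Step 5**
Reactants: 6 5,6-dihydroxy-7-(methoxymethoxy)-4H-chromen-4-one
Product: 7 5-hydroxy-6-methoxy-7-(methoxymethoxy)-4H-chromen-4-one
Conditions: MeI (1.1 equiv), K2CO3 (1.1 equiv), acetone, rt, Ar
Reagents that add atoms: iodomethane, CI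
Why: Williamson methylation with one equivalent of base at room temperature; the free 6-OH should react while the 5-OH, locked in a six-membered hydrogen bond to the C4 carbonyl, stays untouched.

**Step 6**
Reactants: 7 5-hydroxy-6-methoxy-7-(methoxymethoxy)-4H-chromen-4-one; 8 prenyl bromide (1-bromo-3-methylbut-2-ene)
Product: 9 6-methoxy-7-(methoxymethoxy)-5-[(3-methylbut-2-en-1-yl)oxy]-4H-chromen-4-one
Conditions: K2CO3 (2 equiv), DMF, 50 °C
Reagents that add atoms: none
Why: Williamson O-alkylation of the remaining chelated phenol with a reactive allylic bromide under more forcing conditions; attack at the primary carbon of 8 gives the unrearranged prenyl ether.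

**Step 7**
Reactants: 9 6-methoxy-7-(methoxymethoxy)-5-[(3-methylbut-2-en-1-yl)oxy]-4H-chromen-4-one; 10 phenylboronic acid
Product: 11 (2S)-6-methoxy-7-(methoxymethoxy)-5-[(3-methylbut-2-en-1-yl)oxy]-2-phenyl-2,3-dihydro-4H-chromen-4-one
Conditions: [RhCl(C2H4)2]2 (2.5 mol %), (1S,4S)-2,5-diphenylbicyclo[2.2.2]octa-2,5-diene (5.5 mol %), 10 (3 equiv), KOH (0.3 equiv), 1,4-dioxane/H2O 10:1, 40 °C
Reagents that add atoms: none
Why: Hayashi–Miyaura asymmetric 1,4-addition: phenyl passes from boron to monovalent rhodium, the C2=C3 bond of the chromone inserts into Rh–Ph on the face left open by the C2-symmetric diene, and water protonates the oxa-π-allyl rhodium, so C2 is set by the ligand [(1S,4S) antipode expected to give 2S], while the fully O-alkylated substrate offers no acidic OH and the trisubstituted prenyl alkene does not insert.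

**Step 8**
Reactants: 11 (2S)-6-methoxy-7-(methoxymethoxy)-5-[(3-methylbut-2-en-1-yl)oxy]-2-phenyl-2,3-dihydro-4H-chromen-4-one
Product: 14 (2S)-5-hydroxy-6-methoxy-7-(methoxymethoxy)-8-(3-methylbut-2-en-1-yl)-2-phenyl-2,3-dihydro-4H-chromen-4-one, via C6 ortho-dienone 12 (not isolated), via C8-H keto tautomer 13 (not isolated)
Conditions: Eu(fod)3 (10 mol %; fod = 6,6,7,7,8,8,8-heptafluoro-2,2-dimethyloctane-3,5-dionate), ClCH2CH2Cl, 70 °C, Ar
Reagents that add atoms: none
Why: Eu(fod)3 binds O4 and O5 of 11 and promotes an aromatic Claisen [3,3] shift of the prenyl group from O5 to C6 (allylic inversion), giving ortho-dienone 12, which cannot enolise because C6 carries OMe; a Cope [3,3] shift then moves the 1,1-dimethylallyl group to C8 with a second inversion, restoring the 3-methylbut-2-enyl connectivity, and keto tautomer 13 aromatises to phenol 14. The closest known reaction type is the para-Claisen (Claisen–Cope) rearrangement of aryl allyl ethers with both ortho positions substituted, which is known in its europium-catalysed form for 5-prenyloxyflavanones. No ring is closed and no new stereocenter is kept: the sp3 centers at C6 in 12 and at C8 in 13 are transient and vanish on aromatisation. The selectivity needed is delivery to C8 alone, and the substrate secures it: C4a and C6 are fully substituted, C8 is the only CH of ring A and is para to O5, and O7 is capped as the MOM ether. C2 should keep its S configuration because it lies outside the pericyclic array and the medium is non-basic, so the retro-oxa-Michael opening of ring C, the only path to epimerisation, is not triggered. In one operation the step forms the C8–CH2 bond at the most crowded position of ring A and frees the 5-OH, so no direct C-prenylation and no separate O5 deprotection are needed.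

**Step 9**
Reactants: 14 (2S)-5-hydroxy-6-methoxy-7-(methoxymethoxy)-8-(3-methylbut-2-en-1-yl)-2-phenyl-2,3-dihydro-4H-chromen-4-one
Product: 15 agrandol, (2S)-5,7-dihydroxy-6-methoxy-8-(3-methylbut-2-en-1-yl)-2-phenyl-2,3-dihydro-4H-chromen-4-one
Conditions: HCl (3 M aq), MeOH, 40 °C
Reagents that add atoms: none
Why: Acid-catalysed acetal exchange (MOM ether cleavage) in methanol frees the 7-OH without base, so C2 is not exposed to retro-oxa-Michael opening, and the dilute acid at mild temperature should not cyclise the 7-OH onto the prenyl alkene.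

**Compound list**
1 | 3,4,5-trimethoxyphenol | COc1cc(O)cc(OC)c1OC | starting material
2 | 1-(2-hydroxy-4,5,6-trimethoxyphenyl)ethan-1-one | CC(=O)c1c(O)cc(OC)c(OC)c1OC | intermediate
3 | (E)-3-(dimethylamino)-1-(2-hydroxy-4,5,6-trimethoxyphenyl)prop-2-en-1-one | CN(C)/C=C/C(=O)c1c(O)cc(OC)c(OC)c1OC | intermediate (not isolated)
4 | 5,6,7-trimethoxy-4H-chromen-4-one | COc1cc2occc(=O)c2c(OC)c1OC | intermediate
5 | 5,6,7-trihydroxy-4H-chromen-4-one | Oc1cc2occc(=O)c2c(O)c1O | intermediate
6 | 5,6-dihydroxy-7-(methoxymethoxy)-4H-chromen-4-one | COCOc1cc2occc(=O)c2c(O)c1O | intermediate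
7 | 5-hydroxy-6-methoxy-7-(methoxymethoxy)-4H-chromen-4-one | COCOc1cc2occc(=O)c2c(O)c1OC | intermediate
8 | prenyl bromide (1-bromo-3-methylbut-2-ene) | CC(C)=CCBr | starting material
9 | 6-methoxy-7-(methoxymethoxy)-5-[(3-methylbut-2-en-1-yl)oxy]-4H-chromen-4-one | COCOc1cc2occc(=O)c2c(OCC=C(C)C)c1OC | intermediate
10 | phenylboronic acid | OB(O)c1ccccc1 | starting material
11 | (2S)-6-methoxy-7-(methoxymethoxy)-5-[(3-methylbut-2-en-1-yl)oxy]-2-phenyl-2,3-dihydro-4H-chromen-4-one | COc1c(OCOC)cc2c(c1OCC=C(C)C)C(=O)C[C@@H](c1ccccc1)O2 | intermediate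
12 | (2S)-6-methoxy-7-(methoxymethoxy)-6-(2-methylbut-3-en-2-yl)-2-phenyl-2,3-dihydro-4H-chromene-4,5(6H)-dione (both C6 epimers) | COCOC1=CC2=C(C(=O)C[C@@H](c3ccccc3)O2)C(=O)C1(OC)C(C)(C)C=C | intermediate (not isolated)
13 | (2S)-6-methoxy-7-(methoxymethoxy)-8-(3-methylbut-2-en-1-yl)-2-phenyl-2,3-dihydro-4H-chromene-4,5(8H)-dione (both C8 epimers) | COCOC1=C(OC)C(=O)C2=C(O[C@H](c3ccccc3)CC2=O)C1CC=C(C)C | intermediate (not isolated)
14 | (2S)-5-hydroxy-6-methoxy-7-(methoxymethoxy)-8-(3-methylbut-2-en-1-yl)-2-phenyl-2,3-dihydro-4H-chromen-4-one | COc1c(OCOC)c(CC=C(C)C)c2c(c1O)C(=O)C[C@@H](c1ccccc1)O2 | intermediate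
15 | agrandol, (2S)-5,7-dihydroxy-6-methoxy-8-(3-methylbut-2-en-1-yl)-2-phenyl-2,3-dihydro-4H-chromen-4-one | COc1c(O)c(CC=C(C)C)c2c(c1O)C(=O)C[C@@H](c1ccccc1)O2 | target

Total step count: 9
Longest linear sequence: 9 steps (1 to 15)

**Steps most likely to fail**

1. Step 8 (key step). What may go wrong: ionisation of the europium-bound aryl prenyl ether with loss of the prenyl unit, or Lewis-acid-assisted opening and re-closure of ring C that erodes C2. The fallback sets out from 9 and comes back at 15; it runs the relay on the achiral chromone before C2 exists. Heating 9 in N,N-diethylaniline at 190 °C should give 5-hydroxy-6-methoxy-7-(methoxymethoxy)-8-(3-methylbut-2-en-1-yl)-4H-chromen-4-one F1 by the thermal para-Claisen rearrangement. The chelated 5-OH is then capped (NaH, MOMCl, DMF, 0 °C) to give 6-methoxy-5,7-bis(methoxymethoxy)-8-(3-methylbut-2-en-1-yl)-4H-chromen-4-one F2. Rhodium-catalysed addition of 10 under the conditions of step 7 should give (2S)-6-methoxy-5,7-bis(methoxymethoxy)-8-(3-methylbut-2-en-1-yl)-2-phenyl-2,3-dihydro-4H-chromen-4-one F3, and HCl in MeOH removes both MOM groups to reach 15.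

2. Step 7. What may go wrong: slow insertion of the electron-rich, peri-substituted chromone into Rh–Ph so that protodeboronation wins, or poor facial discrimination. The fallback sets out from 9 and comes back at 11; it rebuilds ring C by oxa-Michael closure. Aqueous NaOH in EtOH at 70 °C cleaves the pyranone of 9 (C2 is lost as formate) to give 1-[2-hydroxy-5-methoxy-4-(methoxymethoxy)-6-[(3-methylbut-2-en-1-yl)oxy]phenyl]ethan-1-one F4. Claisen–Schmidt condensation with benzaldehyde (KOH, EtOH, 0 °C to rt) gives (E)-1-[2-hydroxy-5-methoxy-4-(methoxymethoxy)-6-[(3-methylbut-2-en-1-yl)oxy]phenyl]-3-phenylprop-2-en-1-one F5. NaOAc in refluxing EtOH closes it to racemic 6-methoxy-7-(methoxymethoxy)-5-[(3-methylbut-2-en-1-yl)oxy]-2-phenyl-2,3-dihydro-4H-chromen-4-one F6. Preparative chromatography on a chiral stationary phase then separates 11 from (2R)-6-methoxy-7-(methoxymethoxy)-5-[(3-methylbut-2-en-1-yl)oxy]-2-phenyl-2,3-dihydro-4H-chromen-4-one F7.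

3. Step 4. What may go wrong: loss of site selectivity, that is alkylation at O6 or double alkylation, because the mono-anion of the triol is shared between O6 and O7. The fallback sets out from 5 and comes back at 6; it tells the hydroxyls apart by acyl cleavage instead of alkylation. Ac2O in pyridine gives 4-oxo-4H-chromene-5,6,7-triyl triacetate F8. PhSH and imidazole in N-methylpyrrolidone at 0 °C should remove only the 7-acetate, the ester of the most acidic phenol, to give 7-hydroxy-4-oxo-4H-chromene-5,6-diyl diacetate F9. MOMCl and K2CO3 in acetone give 7-(methoxymethoxy)-4-oxo-4H-chromene-5,6-diyl diacetate F10, and catalytic K2CO3 in MeOH at 0 °C removes both acetates to return to 6.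

**Further compounds**
F1 | step 8 | 5-hydroxy-6-methoxy-7-(methoxymethoxy)-8-(3-methylbut-2-en-1-yl)-4H-chromen-4-one | COCOc1c(CC=C(C)C)c2occc(=O)c2c(O)c1OC
F2 | step 8 | 6-methoxy-5,7-bis(methoxymethoxy)-8-(3-methylbut-2-en-1-yl)-4H-chromen-4-one | COCOc1c(CC=C(C)C)c2occc(=O)c2c(OCOC)c1OC
F3 | step 8 | (2S)-6-methoxy-5,7-bis(methoxymethoxy)-8-(3-methylbut-2-en-1-yl)-2-phenyl-2,3-dihydro-4H-chromen-4-one | COc1c(OCOC)c(CC=C(C)C)c2c(c1OCOC)C(=O)C[C@@H](c1ccccc1)O2
F4 | step 7 | 1-[2-hydroxy-5-methoxy-4-(methoxymethoxy)-6-[(3-methylbut-2-en-1-yl)oxy]phenyl]ethan-1-one | CC(=O)c1c(O)cc(OCOC)c(OC)c1OCC=C(C)C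
F5 | step 7 | (E)-1-[2-hydroxy-5-methoxy-4-(methoxymethoxy)-6-[(3-methylbut-2-en-1-yl)oxy]phenyl]-3-phenylprop-2-en-1-one | O=C(/C=C/c1ccccc1)c1c(O)cc(OCOC)c(OC)c1OCC=C(C)C
F6 | step 7 | racemic 6-methoxy-7-(methoxymethoxy)-5-[(3-methylbut-2-en-1-yl)oxy]-2-phenyl-2,3-dihydro-4H-chromen-4-one | COc1c(OCOC)cc2c(c1OCC=C(C)C)C(=O)CC(c1ccccc1)O2
F7 | step 7 | (2R)-6-methoxy-7-(methoxymethoxy)-5-[(3-methylbut-2-en-1-yl)oxy]-2-phenyl-2,3-dihydro-4H-chromen-4-one | COc1c(OCOC)cc2c(c1OCC=C(C)C)C(=O)C[C@H](c1ccccc1)O2
F8 | step 4 | 4-oxo-4H-chromene-5,6,7-triyl triacetate | CC(=O)Oc1cc2occc(=O)c2c(OC(C)=O)c1OC(C)=O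
F9 | step 4 | 7-hydroxy-4-oxo-4H-chromene-5,6-diyl diacetate | CC(=O)Oc1c(O)cc2occc(=O)c2c1OC(C)=O
F10 | step 4 | 7-(methoxymethoxy)-4-oxo-4H-chromene-5,6-diyl diacetate | COCOc1cc2occc(=O)c2c(OC(C)=O)c1OC(C)=O
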